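## Retrosynthetic overview

- The last skeletal bond made is the diaryl ether between O5 of ring A (the trioxygenated ring on the carbinol) and C4 of ring B (the para-phenylene). Before this bond exists, ring A is a 4-O-benzylgallyl ring whose O3–H and O5–H are exchanged by rotation about the C1–carbinol bond, so arylation of either gives the same 18-membered ring and the other becomes the C3 hydroxyl.
- The seco boronic acid comes from the ring B aryl bromide by bromine–lithium exchange and borylation, then base cleavage of the two ring A aryl silyl ethers only.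
- The (S)-carbinol comes from Noyori transfer hydrogenation of the aryl benzyl ketone, itself made by adding a ring D benzylzinc to a ring A aldehyde (from methyl gallate) and oxidising.
- Rings D and C are joined by SNAr; ring B is attached by Wittig olefination and diimide reduction.
- Only one ring is formed, the macrocycle, and it is formed last; hydrogenolysis and buffered desilylation finish the synthesis.

Key step: step 17

Remark on the chemistry: CIP analysis of the given SMILES makes the carbinol centre (S). Ring C is the 1,2,3-trisubstituted bibenzyl ring and ring D the meta-phenylene. The ring C hydroxyl is carried as a benzyl ether, so that only the ring A silyl ethers need selective cleavage and one hydrogenolysis frees both benzylated oxygens.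

## Route

Step 1
Reactants: 1 2-fluoro-3-hydroxybenzaldehyde
Product: 2 3-(benzyloxy)-2-fluorobenzaldehyde
Conditions: BnBr, K2CO3, DMF, rt
Reagents that add atoms: benzyl bromide, BrCc1ccccc1
Why: Williamson etherification of the phenoxide is fast at room temperature, far below the temperature needed for fluoride displacement, and it masks the ring C oxygen whose phenoxide would otherwise deactivate the ring towards the SNAr step.

Step 2
Reactants: 2 3-(benzyloxy)-2-fluorobenzaldehyde; 3 3-hydroxybenzyl alcohol
Product: 4 3-(benzyloxy)-2-[3-(hydroxymethyl)phenoxy]benzaldehyde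
Conditions: K2CO3, DMF, 110 °C
Reagents that add atoms: none
Why: SNAr, in which the ortho formyl group stabilises the Meisenheimer adduct at C2 and carbonate ionises only the phenol of 3, so the ether should form at the phenolic oxygen and leave the benzylic hydroxyl free.

Step 3
Reactants: 5 4-bromobenzyl bromide
Product: 6 (4-bromobenzyl)triphenylphosphonium bromide
Conditions: PPh3, toluene, reflux
Reagents that add atoms: triphenylphosphine, c1ccc(cc1)P(c1ccccc1)c1ccccc1
Why: SN2 quaternisation of the phosphine takes place only at the benzylic bromide, the aryl bromide being inert, and the salt should crystallise from the hot solvent.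

Step 4
Reactants: 4 3-(benzyloxy)-2-[3-(hydroxymethyl)phenoxy]benzaldehyde; 6 (4-bromobenzyl)triphenylphosphonium bromide
Product: 8 (3-{2-(benzyloxy)-6-[2-(4-bromophenyl)ethenyl]phenoxy}phenyl)methanol as an E/Z mixture, via phosphorus ylide 7 (not isolated)
Conditions: K2CO3, 18-crown-6 (cat.), CH2Cl2, reflux
Reagents that add atoms: none
Why: Wittig olefination with a semi-stabilised benzylic ylide, generated under solid–liquid phase-transfer conditions that tolerate the free alcohol; the alkene geometry is irrelevant because the double bond is saturated next.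

Step 5
Reactants: 8 stilbene alcohol (E/Z mixture)
Product: 9 (3-{2-(benzyloxy)-6-[2-(4-bromophenyl)ethyl]phenoxy}phenyl)methanol
Conditions: TsNHNH2, NaOAc, THF/H2O, reflux
Reagents that add atoms: none
Why: Diimide reduction transfers two hydrogens concertedly to the stilbene double bond and, unlike hydrogen over palladium, should leave the aryl bromide and the benzyl ether untouched.

Step 6
Reactants: 9 bibenzyl alcohol
Product: 10 1-(benzyloxy)-3-[2-(4-bromophenyl)ethyl]-2-[3-(chloromethyl)phenoxy]benzene
Conditions: SOCl2, DMF (cat.), CH2Cl2, 0 °C to rt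
Reagents that add atoms: thionyl chloride, O=S(Cl)Cl
Why: Chlorodehydroxylation of a primary benzylic alcohol through its chlorosulfite is reliable, and the chloride is preferred to the bromide because it inserts zinc with less Wurtz coupling.

Step 7
Reactants: 11 methyl gallate
Product: 12 methyl 4-(benzyloxy)-3,5-dihydroxybenzoate
Conditions: BnBr (1.0 equiv), KHCO3, KI (cat.), DMF, rt
Reagents that add atoms: benzyl bromide, BrCc1ccccc1
Why: Williamson etherification under a weak base should alkylate mainly the 4-hydroxyl, the most acidic because it is para to the ester, leaving the two meta hydroxyls free and equivalent.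

Step 8
Reactants: 12 methyl 4-(benzyloxy)-3,5-dihydroxybenzoate
Product: 13 methyl 4-(benzyloxy)-3,5-bis[(tert-butyldimethylsilyl)oxy]benzoate
Conditions: TBSCl, imidazole, DMF, rt
Reagents that add atoms: tert-butyldimethylsilyl chloride, CC(C)(C)[Si](C)(C)Cl
Why: Imidazole-promoted silylation of phenols; aryl silyl ethers are chosen because mild base removes them later without touching an alkyl silyl ether.

Step 9
Reactants: 13 methyl 4-(benzyloxy)-3,5-bis[(tert-butyldimethylsilyl)oxy]benzoate
Product: 14 {4-(benzyloxy)-3,5-bis[(tert-butyldimethylsilyl)oxy]phenyl}methanol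
Conditions: iBu2AlH, CH2Cl2, −78 to 0 °C; Rochelle salt work-up
Reagents that add atoms: none
Why: Hydride reduction of the ester to the primary alcohol with iBu2AlH should leave aryl silyl and benzyl ethers intact.

Step 10
Reactants: 14 {4-(benzyloxy)-3,5-bis[(tert-butyldimethylsilyl)oxy]phenyl}methanol
Product: 15 4-(benzyloxy)-3,5-bis[(tert-butyldimethylsilyl)oxy]benzaldehyde
Conditions: Dess–Martin periodinane, CH2Cl2, rt
Reagents that add atoms: none
Why: Dess–Martin oxidation of a benzylic alcohol stops at the aldehyde under nearly neutral conditions that the silyl ethers tolerate.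

Step 11
Reactants: 10 ring D benzylic chloride; 15 4-(benzyloxy)-3,5-bis[(tert-butyldimethylsilyl)oxy]benzaldehyde
Product: 17 racemic 1-{4-(benzyloxy)-3,5-bis[(tert-butyldimethylsilyl)oxy]phenyl}-2-(3-{2-(benzyloxy)-6-[2-(4-bromophenyl)ethyl]phenoxy}phenyl)ethan-1-ol, via benzylzinc chloride 16 (not isolated)
Conditions: Zn dust, LiCl, THF, 25 °C; then 15, MgCl2, THF, 25 °C; aq NH4Cl
Reagents that add atoms: none
Why: LiCl-promoted insertion of zinc into the benzylic C–Cl bond is much faster than into an aryl bromide, and the benzylzinc should add 1,2 to the aldehyde once MgCl2 activates the carbonyl (organozinc addition); the carbinol is racemic here and its configuration is set in step 13.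

Step 12
Reactants: 17 racemic diarylethanol
Product: 18 1-{4-(benzyloxy)-3,5-bis[(tert-butyldimethylsilyl)oxy]phenyl}-2-(3-{2-(benzyloxy)-6-[2-(4-bromophenyl)ethyl]phenoxy}phenyl)ethan-1-one
Conditions: Dess–Martin periodinane, CH2Cl2, 0 °C to rt
Reagents that add atoms: none
Why: Dess–Martin oxidation of the secondary benzylic alcohol gives the aryl benzyl ketone and erases the racemic centre so that it can be rebuilt under catalyst control.

Step 13
Reactants: 18 aryl benzyl ketone
Product: 19 (1S)-1-{4-(benzyloxy)-3,5-bis[(tert-butyldimethylsilyl)oxy]phenyl}-2-(3-{2-(benzyloxy)-6-[2-(4-bromophenyl)ethyl]phenoxy}phenyl)ethan-1-ol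
Conditions: RuCl[(S,S)-TsDPEN](p-cymene) (2 mol %), HCO2H/Et3N (5:2), CH2Cl2, 30 °C
Reagents that add atoms: none
Why: Noyori asymmetric transfer hydrogenation, in which the ruthenium hydride and the ligand N–H deliver hydride and proton through an outer-sphere transition state with ring A held against the cymene ligand by a CH/π contact; the (S,S) ligand should give the (S)-carbinol, in the same sense as acetophenone gives (S)-1-phenylethanol.

Step 14
Reactants: 19 (S)-diarylethanol
Product: 20 (S)-carbinol tert-butyldimethylsilyl ether of 19 (ring B bromide carrying three silyl ethers)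
Conditions: TBSCl, imidazole, DMAP (cat.), DMF, rt
Reagents that add atoms: tert-butyldimethylsilyl chloride, CC(C)(C)[Si](C)(C)Cl
Why: Silylation at oxygen does not touch the C–O bond of the stereocentre, and the alkyl silyl ether blocks ionisation and later hydrogenolysis of the electron-rich benzylic position.

Step 15
Reactants: 20 (S)-tris-silyl ether aryl bromide
Product: 23 {4-[2-(3-(benzyloxy)-2-{3-[(2S)-2-{4-(benzyloxy)-3,5-bis[(tert-butyldimethylsilyl)oxy]phenyl}-2-[(tert-butyldimethylsilyl)oxy]ethyl]phenoxy}phenyl)ethyl]phenyl}boronic acid, via aryllithium 21 (not isolated), via lithium triisopropoxyborate 22 (not isolated)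
Conditions: B(OiPr)3, n-BuLi, THF/toluene, −78 °C (in situ quench); then 1 M HCl to pH 5, 0 °C
Reagents that add atoms: triisopropyl borate, CC(C)OB(OC(C)C)OC(C)C; water, O
Why: Bromine–lithium exchange at −78 °C is faster than attack of the alkyllithium on silicon or on benzylic hydrogens, the aryllithium is trapped by the borate as it forms, and mild acid hydrolysis should give the boronic acid directly (lithiation–borylation).

Step 16
Reactants: 23 tris-silylated ring B boronic acid
Product: 24 {4-[2-(3-(benzyloxy)-2-{3-[(2S)-2-[4-(benzyloxy)-3,5-dihydroxyphenyl]-2-[(tert-butyldimethylsilyl)oxy]ethyl]phenoxy}phenyl)ethyl]phenyl}boronic acid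
Conditions: Cs2CO3 (2 equiv), DMF/H2O (10:1), rt, argon; pH 6 buffer work-up
Reagents that add atoms: none
Why: Base-mediated cleavage of aryl silyl ethers is selective because a phenoxide is a far better leaving group from silicon than an alkoxide, so the two ring A phenols should be freed while the carbinol silyl ether and the boronic acid (as its boronate) persist.

Step 17
Reactants: 24 seco boronic acid with the symmetric ring A diol
Product: 25 18-membered macrocycle with (S)-carbinol silyl ether, ring A 3-hydroxyl free, ring A 4-O-benzyl and ring C O-benzyl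
Conditions: Cu(OAc)2 (2 equiv), pyridine (10 equiv), 4 Å MS, CH2Cl2, O2 (1 atm), rt; 24 added by syringe pump over 24 h to about 1 mM
Reagents that add atoms: none
Why: Chan–Lam oxidative etherification, in which the ring B aryl group passes from boron to divalent copper, a ring A phenoxide binds, oxidation to trivalent copper is followed by C–O reductive elimination, and O2 returns monovalent copper to the divalent state so that copper diacetate is not consumed overall. The closest known reaction type is the copper diacetate and amine mediated coupling of arylboronic acids with phenols in its intramolecular, macrocyclic diaryl ether form. The one ring closed is the 18-membered macrocycle, formed by intramolecular aryl–oxygen bond formation between C4 of ring B and O5 of ring A at room temperature. No stereocentre is created, and the silylated (S)-carbinol is not affected by the neutral conditions. The step needs ring closure over oligomerisation and mono- over bis-arylation: slow addition into a dilute copper suspension keeps the concentration of free boronic acid low, the two ring A hydroxyls are interchanged by aryl rotation so either leads to 25, and a cyclised molecule has no boron left for its second hydroxyl. The 4-O-benzyl group keeps ring A from being an oxidisable pyrogallol, and the sieves suppress hydroxylation of the boronic acid by water.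

Step 18
Reactants: 25 benzyl-protected macrocycle
Product: 26 (S)-carbinol tert-butyldimethylsilyl ether of the target (ring A catechol and ring C phenol free)
Conditions: H2 (1 atm), 10% Pd/C, EtOAc, rt
Reagents that add atoms: none
Why: Catalytic hydrogenolysis should cleave both benzyl aryl ethers, while the silyl group shields the electron-rich benzylic C–O bond from reduction and ethyl acetate avoids the silyl ether loss seen with palladium in methanol.

Step 19
Reactants: 26 mono-silylated macrocyclic triol
Product: 27 target CNP0333307.1, the (S)-carbinol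
Conditions: Bu4NF/AcOH (1:1), THF, 0 °C to rt, argon
Reagents that add atoms: none
Why: Fluoride-induced desilylation buffered with acetic acid keeps the ring A 4-hydroxyl protonated, so the para-hydroxybenzylic carbinol should not ionise to a quinone methide and the stereocentre is kept.

## Compound list

1 | 2-fluoro-3-hydroxybenzaldehyde | O=Cc1cccc(O)c1F | starting material
2 | 3-(benzyloxy)-2-fluorobenzaldehyde | O=Cc1cccc(OCc2ccccc2)c1F | intermediate
3 | 3-hydroxybenzyl alcohol | OCc1cccc(O)c1 | starting material
4 | 3-(benzyloxy)-2-[3-(hydroxymethyl)phenoxy]benzaldehyde | O=Cc1cccc(OCc2ccccc2)c1Oc1cccc(c1)CO | intermediate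
5 | 4-bromobenzyl bromide | BrCc1ccc(Br)cc1 | starting material
6 | (4-bromobenzyl)triphenylphosphonium bromide | [Br-].Brc1ccc(cc1)C[P+](c1ccccc1)(c1ccccc1)c1ccccc1 | intermediate
7 | (4-bromobenzylidene)triphenylphosphorane (not isolated) | Brc1ccc(cc1)C=P(c1ccccc1)(c1ccccc1)c1ccccc1 | intermediate
8 | (3-{2-(benzyloxy)-6-[2-(4-bromophenyl)ethenyl]phenoxy}phenyl)methanol, E/Z mixture | Brc1ccc(cc1)C=Cc1cccc(OCc2ccccc2)c1Oc1cccc(c1)CO | intermediate
9 | (3-{2-(benzyloxy)-6-[2-(4-bromophenyl)ethyl]phenoxy}phenyl)methanol | Brc1ccc(cc1)CCc1cccc(OCc2ccccc2)c1Oc1cccc(c1)CO | intermediate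
10 | 1-(benzyloxy)-3-[2-(4-bromophenyl)ethyl]-2-[3-(chloromethyl)phenoxy]benzene | Brc1ccc(cc1)CCc1cccc(OCc2ccccc2)c1Oc1cccc(c1)CCl | intermediate
11 | methyl gallate | COC(=O)c1cc(O)c(O)c(O)c1 | starting material
12 | methyl 4-(benzyloxy)-3,5-dihydroxybenzoate | COC(=O)c1cc(O)c(OCc2ccccc2)c(O)c1 | intermediate
13 | methyl 4-(benzyloxy)-3,5-bis[(tert-butyldimethylsilyl)oxy]benzoate | COC(=O)c1cc(O[Si](C)(C)C(C)(C)C)c(OCc2ccccc2)c(O[Si](C)(C)C(C)(C)C)c1 | intermediate
14 | {4-(benzyloxy)-3,5-bis[(tert-butyldimethylsilyl)oxy]phenyl}methanol | OCc1cc(O[Si](C)(C)C(C)(C)C)c(OCc2ccccc2)c(O[Si](C)(C)C(C)(C)C)c1 | intermediate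
15 | 4-(benzyloxy)-3,5-bis[(tert-butyldimethylsilyl)oxy]benzaldehyde | O=Cc1cc(O[Si](C)(C)C(C)(C)C)c(OCc2ccccc2)c(O[Si](C)(C)C(C)(C)C)c1 | intermediate
16 | benzylzinc chloride from 10 (not isolated) | Brc1ccc(cc1)CCc1cccc(OCc2ccccc2)c1Oc1cccc(c1)C[Zn]Cl | intermediate
17 | racemic 1-(ring A aryl)-2-(ring D aryl)ethan-1-ol (full name in step 11) | Brc1ccc(cc1)CCc1cccc(OCc2ccccc2)c1Oc1cccc(c1)CC(O)c1cc(O[Si](C)(C)C(C)(C)C)c(OCc2ccccc2)c(O[Si](C)(C)C(C)(C)C)c1 | intermediate
18 | aryl benzyl ketone (full name in step 12) | Brc1ccc(cc1)CCc1cccc(OCc2ccccc2)c1Oc1cccc(c1)CC(=O)c1cc(O[Si](C)(C)C(C)(C)C)c(OCc2ccccc2)c(O[Si](C)(C)C(C)(C)C)c1 | intermediate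
19 | (1S)-alcohol (full name in step 13) | Brc1ccc(cc1)CCc1cccc(OCc2ccccc2)c1Oc1cccc(c1)C[C@H](O)c1cc(O[Si](C)(C)C(C)(C)C)c(OCc2ccccc2)c(O[Si](C)(C)C(C)(C)C)c1 | intermediate
20 | (S)-carbinol tert-butyldimethylsilyl ether of 19 | Brc1ccc(cc1)CCc1cccc(OCc2ccccc2)c1Oc1cccc(c1)C[C@H](O[Si](C)(C)C(C)(C)C)c1cc(O[Si](C)(C)C(C)(C)C)c(OCc2ccccc2)c(O[Si](C)(C)C(C)(C)C)c1 | intermediate
21 | ring B aryllithium from 20 (not isolated) | [Li]c1ccc(cc1)CCc1cccc(OCc2ccccc2)c1Oc1cccc(c1)C[C@H](O[Si](C)(C)C(C)(C)C)c1cc(O[Si](C)(C)C(C)(C)C)c(OCc2ccccc2)c(O[Si](C)(C)C(C)(C)C)c1 | intermediate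
22 | lithium aryl(triisopropoxy)borate (not isolated) | [Li+].CC(C)O[B-](OC(C)C)(OC(C)C)c1ccc(cc1)CCc1cccc(OCc2ccccc2)c1Oc1cccc(c1)C[C@H](O[Si](C)(C)C(C)(C)C)c1cc(O[Si](C)(C)C(C)(C)C)c(OCc2ccccc2)c(O[Si](C)(C)C(C)(C)C)c1 | intermediate
23 | tris-silylated ring B boronic acid (full name in step 15) | OB(O)c1ccc(cc1)CCc1cccc(OCc2ccccc2)c1Oc1cccc(c1)C[C@H](O[Si](C)(C)C(C)(C)C)c1cc(O[Si](C)(C)C(C)(C)C)c(OCc2ccccc2)c(O[Si](C)(C)C(C)(C)C)c1 | intermediate
24 | seco ring B boronic acid with free ring A 3,5-diol (full name in step 16) | OB(O)c1ccc(cc1)CCc1cccc(OCc2ccccc2)c1Oc1cccc(c1)C[C@H](O[Si](C)(C)C(C)(C)C)c1cc(O)c(OCc2ccccc2)c(O)c1 | intermediate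
25 | 18-membered macrocycle, (S)-carbinol silyl ether, ring A 3-OH free, ring A 4-OBn, ring C OBn | Oc1cc2cc(c1OCc1ccccc1)Oc1ccc(cc1)CCc1cccc(OCc3ccccc3)c1Oc1cccc(c1)C[C@@H]2O[Si](C)(C)C(C)(C)C | intermediate
26 | (S)-carbinol tert-butyldimethylsilyl ether of the target | Oc1cc2cc(c1O)Oc1ccc(cc1)CCc1cccc(O)c1Oc1cccc(c1)C[C@@H]2O[Si](C)(C)C(C)(C)C | intermediate
27 | CNP0333307.1, (S)-configured macrocyclic bis(bibenzyl)-type carbinol | Oc1cc2cc(c1O)Oc1ccc(cc1)CCc1cccc(O)c1Oc1cccc(c1)C[C@@H]2O | target

## Step count and risks

Total step count: 19. Longest linear sequence: 14 steps (steps 1, 2, 4, 5, 6, 11 to 19, from 2-fluoro-3-hydroxybenzaldehyde).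

Steps most likely to fail:

Step 17. Intermolecular coupling to oligomers, protodeboronation and oxidative hydroxylation of the boronic acid may outrun ring closure. The fallback closes the same ether bond from the halide rather than from boron. It sets out from 20: Cs2CO3 in DMF/H2O at rt would free the two ring A phenols selectively to give the bromo diol F1. An intramolecular Ullmann etherification (CuI, N,N-dimethylglycine, Cs2CO3, dioxane, 90 °C, slow addition at high dilution) would then join either equivalent phenol to ring B. This comes back to the route at 25 and bypasses steps 15 and 16.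

Step 11. Wurtz-type homocoupling during zinc insertion, or slow addition of the organozinc to the electron-rich aldehyde, may erode the fragment union. The fallback reverses the polarity of the coupling. It sets out from 15: 1,3-propanedithiol with catalytic BF3·OEt2 in CH2Cl2 at 0 °C would give the 2-aryl-1,3-dithiane F2. Deprotonation with n-BuLi in THF at −40 °C would give the 2-lithio dithiane F3, and alkylation with chloride 10 the 2-aryl-2-benzyl dithiane F4. Hydrolysis with MeI and CaCO3 in MeCN/H2O would release the ketone, coming back to the route at 18 and making step 12 unnecessary.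

Step 15. Incomplete halogen–metal exchange, attack of the alkyllithium on silicon or on benzylic hydrogens, and loss of boron during acidic work-up may lower the supply of boronic acid. The fallback replaces lithiation by palladium catalysis. It sets out from 20: Miyaura borylation (B2pin2, Pd(dppf)Cl2, KOAc, dioxane, 80 °C) would give the pinacol boronate F5. Oxidative cleavage of the pinacol unit (NaIO4, NH4OAc, acetone/H2O, rt), done while the ring A phenols are still silylated, would give the free boronic acid and come back to the route at 23.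

## Further compounds

F1 | step 17 | ring B bromide with free ring A 3,5-diol and (S)-carbinol silyl ether | Brc1ccc(cc1)CCc1cccc(OCc2ccccc2)c1Oc1cccc(c1)C[C@H](O[Si](C)(C)C(C)(C)C)c1cc(O)c(OCc2ccccc2)c(O)c1
F2 | step 11 | 2-{4-(benzyloxy)-3,5-bis[(tert-butyldimethylsilyl)oxy]phenyl}-1,3-dithiane | S1CCCSC1c1cc(O[Si](C)(C)C(C)(C)C)c(OCc2ccccc2)c(O[Si](C)(C)C(C)(C)C)c1
F3 | step 11 | 2-lithio derivative of dithiane F2 | [Li]C1(SCCCS1)c1cc(O[Si](C)(C)C(C)(C)C)c(OCc2ccccc2)c(O[Si](C)(C)C(C)(C)C)c1
F4 | step 11 | 2-(ring A aryl)-2-(ring D benzyl)-1,3-dithiane | Brc1ccc(cc1)CCc1cccc(OCc2ccccc2)c1Oc1cccc(c1)CC1(SCCCS1)c1cc(O[Si](C)(C)C(C)(C)C)c(OCc2ccccc2)c(O[Si](C)(C)C(C)(C)C)c1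
F5 | step 15 | ring B pinacol boronate of 20 | CC1(C)OB(OC1(C)C)c1ccc(cc1)CCc1cccc(OCc2ccccc2)c1Oc1cccc(c1)C[C@H](O[Si](C)(C)C(C)(C)C)c1cc(O[Si](C)(C)C(C)(C)C)c(OCc2ccccc2)c(O[Si](C)(C)C(C)(C)C)c1
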